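In a one-step world the starting material would turn into target, and a flask left longer would simply hold more target. I read the earlier runs to see whether that world was ours.

| setting | oak | maple | south | west | east |
|---|---|---|---|---|---|
| starting material | 0.045 M | 0.068 M | 0.091 M | 0.091 M | 0.091 M |
| partner | 0.164 M | 0.164 M | 0.164 M | 0.164 M | 0.164 M |
| remark | run made earlier | run made earlier |  |  |  |
| time |  |  | 2.5 d | 6.0 d | 15 d |

| run | time / h | intermediate / % | homo product / % | target / % | starting material / % |
|---|---|---|---|---|---|
| oak | 4.00 | 7 | 1 | 14 | 82 |
| oak | 12.0 | 10 | 5 | 37 | 49 |
| oak | 20.0 | 9 | 9 | 51 | 30 |
| oak | 30.0 | 11 | 15 | 59 | 20 |
| oak | 50.0 | 6 | 23 | 67 | 7 |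
| maple | 4.00 | 8 | 1 | 14 | 81 |
| maple | 12.0 | 12 | 6 | 34 | 49 |
| maple | 20.0 | 9 | 12 | 47 | 32 |
| maple | 30.0 | 9 | 14 | 59 | 16 |
| maple | 50.0 | 5 | 25 | 66 | 7 |

(each reading ± 1.5 percentage points)

- a species is counted by the starting material in it: one homo product counts as two
- the numbers in the tables scatter by 1.5 percentage points (one standard deviation)
- a reading or a percentage of target counts all its forms, free or not

- which of these there is most of at the end, counted by the starting material in it, south (homo product / starting material / intermediate / target)
- which of these there is most of at the end, counted by the starting material in it, west (homo product / starting material / intermediate / target)
- which of these there is most of at the end, counted by the starting material in it, east (homo product / starting material / intermediate / target)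
- how much there is at the end of the one of these that leads, in percent of the starting material charged: south
- how much there is at the end of the one of these that leads, in percent of the starting material charged: west
- how much there is at the end of the one of these that leads, in percent of the starting material charged: east

The starting material behaved simply: in oak it lost a power of ten every 43.0 h, so I expected about 4.04% of it in south at the end. The intermediate broke the one-step picture. In the oak readings its ratio to the starting material grew ten times between 4.00 h and 50.0 h, so it seemed to be outliving what made it. Homo product was still climbing too: in maple it gained 11 percentage points over the last span, more than the 7% of starting material still there. I took it that target was paying for this through the intermediate, which would make target the kinetic product and homo product the thermodynamic one (kinetic against thermodynamic control). I put the pace in concentration, pooled oak and maple, and assumed that it would carry over unchanged to a larger charge: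

pace of homo product = gains in oak and maple, each times its charge, over the two spans = 0.277 mM h⁻¹

time = last oak target × charge of south / pace = 9.17 d

I called this the emptying time: the target in a flask divided by the pace of homo product. As a straight line it emptied east before its 15 d. That was the weak link, since a pace paid for by target should shrink with target. So I reforged it as a decay, losing a power of ten in 21.1 d, counted from 50.0 h and starting at the 67% that oak read then, which I assumed for south, west and east as well:

target = starting target × exp(−time since then / emptying time): south 64.0%, west 43.7%, east 16.4%

Giving the remainder, less 6% of intermediate, to homo product, I committed to target in south, but to homo product in west at 50.3% and in east at 77.6%.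

The forecast gave target at 69% for south, target at 72% for west and target at 72% for east, holding that “Homo needs no feed from target”.

The flasks gave target at 63.8% in south, target at 54.0% in west and homo product at 68.6% in east.

    partner + intermediate ⇌ target (K = 37.0 M⁻¹, k = 0.00110 M⁻¹ s⁻¹)
    crystals ⇌ target, rate k2*(cs2 - [target]) while solid is left; crystals form when [target] > cs2 (solubility = 15.0 mM, k = 8.90 × 10⁻⁵ s⁻¹)
    starting material → intermediate (k = 1.60 × 10⁻⁵ s⁻¹)
    2 intermediate → homo product (k = 0.00180 M⁻¹ s⁻¹)

South held 63.8% of target against my 64.0%, but west kept target ahead, 54.0% against 42.5% of homo product, where I had the order reversed. East's target fell from 49.1% at 7.50 d to 28.4% at 15.0 d, which in my decay formula means an emptying time of 13.7 d, longer than my 9.17 d. For the neighbour of east charged with 0.055 M, the same reckoning gave 5.54 d and 6.51% of target; it held 21.6%. East had not come to rest: left ten times as long, its target fell a further 27 points, to 1.07%, with homo product at 98.7%.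

The numbers in the tables are calculated with made-up constants, and the scatter is random.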